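**Assumption:** serpyllin (13) is achiral. Compounds 6, 9, 10 and 12 each carry one stereocentre, are formed racemic and lose it on the way, so no configuration has to be set.

Locants: flavone numbering for 13 (O1, C2, C3, C4, C4a, C5–C8, C8a; ring B primed). "Pyranone C2–C6" refers to the monocyclic 4-pyranone (aryl on C2, carbonyl C4). "Cyclobutenone C1–C4" has C1 as the carbonyl and C4 as the quaternary carbon. TMP = 2,2,6,6-tetramethylpiperidid-1-yl.

## The problem

Serpyllin has no stereocentre; its difficulty lies in ring A, where all six positions differ: C5–OH (free, hydrogen-bonded to C4=O), C6–H, C7–OMe, C8–OMe, C8a–O1 and C4a–C4. The molecule carries five methyl ethers and one free phenol, so O5 must be told apart from the oxygens on C7, C8, C2', C3' and C4'. Classical closure of ring C from a 2,6-dioxygenated aryl ketone can use either ortho oxygen and so give the 5,7,8- or the 5,6,7-pattern. 5-Hydroxyflavones of this kind can also pass from one pattern to the other in hot acid (Wessely–Moser rearrangement), so strong acid late in a route is a liability. Ring B is an electron-rich, ortho-substituted 1,2,3-trimethoxyphenyl group that competes in any late oxidation or electrophilic substitution aimed at ring A. The aryl methyl ethers will not survive BBr3, AlCl3 or HBr; the 4-pyranone is opened by hydroxide or alkoxide and is O-alkylated at its carbonyl by hard alkylating agents.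

The feature that makes the key step possible is this: in ring A the free C5–OH stands para to C8–OMe, the C6–H/C7–OMe edge lies between them on one side, and on the other side the fusion bond C8a–C4a is at the same time the O1-bearing C=C (pyranone C6=C5) of a 2-aryl-4-pyranone. This is the array that a 4-alkenyl-3,4-dimethoxycyclobutenone delivers on electrocyclic ring expansion:

| Cyclobutenone atom | Becomes in 13 |
|---|---|
| C1 (C=O) | C5–OH |
| C2–H | C6–H |
| C3–OMe | C7–OMe |
| C4–OMe | C8–OMe |
| alkene on C4 | C8a=C4a |

Ring A therefore need not be bought as an arene and re-decorated.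

## Retrosynthesis

**13 ⇒ 10.** The C5–C4a bond of ring A is cut and C5 is reconnected to C8, which turns the benzenoid ring into cyclobutenone 10 (3,4-dimethoxy-4-(6-aryl-4-oxopyran-2-yl)cyclobut-2-enone), an isomer of 13. Cutting ring C instead (O1–C2, C2–C3 or C2–C1') leaves the whole ring A problem in a purchased or separately made arene. This cut makes ring A from a four-carbon unit and the pyranone C5=C6 bond, and connectivity alone fixes where H, OMe, OMe and OH end up. The free hydroxyl comes from the ketene carbonyl, so no ether is cleaved, and O1–C8a exists before ring A does, so ring C cannot close the wrong way. The forward reaction must open 10 to dienylketene 11 with the pyranonyl group turned inward, close 11 onto pyranone C5 to dienone 12, and enolise.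

**10 ⇒ 9.** The O8–CH3 bond is cut: 10 is the methyl ether of tertiary carbinol 9. The methyl that distinguishes O8 from O5 is attached while the two oxygens are still an alcohol and a ketone, which is simpler than any selective methylation or demethylation of a hydroquinone. The forward reaction must methylate a hindered, base-sensitive carbinol without touching the pyranone carbonyl.

**9 ⇒ 4 + 7.** The bond between cyclobutenone C4 and pyranone C6 (the future C8–C8a bond) is cut, giving 2-(2,3,4-trimethoxyphenyl)-4H-pyran-4-one 4 and methyl semisquarate 7. Forward, 4 is metalated at pyranone C6 to organomagnesium 8, which adds to the carbonyl of 7 that is not a vinylogous ester. Both fragments are small and carry every substituent of the target. The forward reaction needs site-selective deprotonation at the C–H next to the ring oxygen and carbonyl-selective 1,2-addition.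

**4 ⇒ 1 + 2.** The pyranone is cut at O1–C6 and C2–C3: C-acylation of the enolate of (E)-4-methoxybut-3-en-2-one 1 with 2,3,4-trimethoxybenzoyl chloride 2 gives diketone 3, which cyclises with loss of methanol. This brings in ring B with its three methoxy groups in one operation from two catalogue compounds.

**7 ⇒ 5.** Methyl semisquarate 7 comes from dimethyl squarate 5 by reduction of one carbonyl to carbinol 6 and acid-induced carbonyl transposition. This replaces one C–OMe of the squarate by C–H, which is what distinguishes C6–H from C7–OMe in 13.

## Roads not taken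

**Alternative 1:** (the route most chemists would draw first) Ring C is cut at O1–C2 and C2–C3, leading to 1-(2-hydroxy-3,4,6-trimethoxyphenyl)ethanone A1 and acid chloride 2. Forward: O-aroylation, Baker–Venkataraman 1,3-acyl shift to diketone A2, acid cyclodehydration to the hexamethyl ether A3, and cleavage of the C5 methyl ether alone with BCl3. This would very probably work. The chosen plan is preferred for these reasons:
- A1 is not a simple building block; its oxygen pattern needs a multistep preparation with its own selective demethylation.
- Six methyl ethers are made so that one can be destroyed.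
- The last step is a Lewis-acid treatment of exactly the flavone type that can equilibrate to the 5,6,7-series.
- Counting the preparation of A1, the sequence is about twice as long, and no ring is constructed in a way that places substituents.

**Alternative 2:** The C2–C1' bond is cut, leading to 5-(benzyloxy)-7,8-dimethoxy-4H-chromen-4-one A4 and 1-iodo-2,3,4-trimethoxybenzene. Forward: C2-zincation of A4 with TMPZnCl·LiCl, Negishi coupling under Pd(PPh3)4 (zerovalent palladium), then hydrogenolysis of the benzyl group. The aryl–heteroaryl bond is not the hard part of the molecule. A4 needs the same tetra-oxygenated acetophenone as Alternative 1 plus a protecting group on O5, so the ring A problem is untouched and two steps are added.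

**Alternative 3:** The same ring A bonds are cut as in the chosen plan, but for a Dötz benzannulation: carbene complex A5, (CO)5Cr=C(OMe)(pyranonyl) of zerovalent chromium, reacts with methoxyacetylene. CO insertion would give C5–OH and the carbene carbon C8–OMe, the same para relation. The weakness is the alkyne. Terminal alkynes insert so that their substituent ends up next to the CO-derived carbon, which would put the methoxy group on C6 and give the 5-hydroxy-6,8-dimethoxy isomer A6. Alkoxyalkynes are also poor partners because they tend to insert without CO incorporation or to polymerise, and the route needs stoichiometric Cr(CO)6 and the same metalated pyranone. The cyclobutenedione carries C6–H and C7–OMe in fixed positions, so no regiochemical question arises in the ring-forming step.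

Key step: step 5

## Route

Step 1
Reactants: 1 (E)-4-methoxybut-3-en-2-one; 2 2,3,4-trimethoxybenzoyl chloride
Product: 4 2-(2,3,4-trimethoxyphenyl)-4H-pyran-4-one, via enol-ether diketone 3 (not isolated)
Conditions: 1 (2 equiv), LiN(SiMe3)2 (2 equiv), THF, −78 °C; 2 (1 equiv), −78 °C; 1 M HCl quench; crude 3, CF3CO2H (0.2 equiv), toluene, rt
Reagents that add atoms: none
Why: Claisen-type C-acylation of the kinetic lithium dienolate of 1 (deprotonated at the methyl group) by 2, with the second equivalent of enolate taking up the acidic diketone proton and so preventing diacylation; with acid the enol oxygen of the aryl ketone adds 6-endo to the methoxyvinyl ketone and methanol is expelled (addition–elimination), the standard construction of 2-substituted 4-pyranones.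

Step 2
Reactants: 5 dimethyl squarate (3,4-dimethoxycyclobut-3-ene-1,2-dione)
Product: 7 3-methoxycyclobut-3-ene-1,2-dione, via hydroxycyclobutenone 6 (not isolated)
Conditions: LiAlH(OtBu)3 (1.05 equiv), THF, −78 to −20 °C; then 6 M HCl, CH2Cl2, 0 °C to rt
Reagents that add atoms: water (O)
Why: The hindered hydride reduces one of the two equivalent carbonyl groups of 5 by 1,2-addition and stops because the remaining carbonyl of 6 is a vinylogous ester; acid ionises the carbinol to an allyl cation with the C2 methoxy group at its far end, water adds there and methanol leaves (1,3-carbonyl transposition), the known route from dialkyl squarates to alkyl semisquarates.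

Step 3
Reactants: 4 2-(2,3,4-trimethoxyphenyl)-4H-pyran-4-one; 7 3-methoxycyclobut-3-ene-1,2-dione
Product: 9 4-hydroxy-3-methoxy-4-[4-oxo-6-(2,3,4-trimethoxyphenyl)-4H-pyran-2-yl]cyclobut-2-en-1-one (racemic), via C6-magnesiated pyranone 8 (not isolated)
Conditions: 4, TMPMgCl·LiCl (1.1 equiv), THF, −40 °C, 30 min; 7 (1.2 equiv), THF, −78 °C; H2O, −78 °C to rt
Reagents that add atoms: none
Why: Deprotonative magnesiation with a hindered TMP amide is expected at pyranone C6, the only vinylic C–H next to the ring oxygen and the position at which TMP bases of magnesium and zinc metalate 4-pyranones and chromones; 8 then adds 1,2 to the ketone-like carbonyl of 7 (the one bonded to the methoxy-bearing carbon), the other being deactivated as a vinylogous ester, as in organometallic additions to alkoxycyclobutenediones. The new stereocentre is formed racemic and disappears in step 5.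

Step 4
Reactants: 9 4-hydroxy-3-methoxy-4-[4-oxo-6-(2,3,4-trimethoxyphenyl)-4H-pyran-2-yl]cyclobut-2-en-1-one
Product: 10 3,4-dimethoxy-4-[4-oxo-6-(2,3,4-trimethoxyphenyl)-4H-pyran-2-yl]cyclobut-2-en-1-one (racemic)
Conditions: MeI (10 equiv), Ag2O (1.5 equiv), 4 Å MS, MeCN, rt, dark
Reagents that add atoms: iodomethane (CI)
Why: Purdie methylation of the tertiary carbinol under near-neutral conditions, the usual way to cap 4-hydroxycyclobutenones without base-induced ring cleavage; the C8 methyl goes on while the future C5 oxygen is still a ketone, so the two oxygens cannot be confused.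

Step 5
Reactants: 10 3,4-dimethoxy-4-[4-oxo-6-(2,3,4-trimethoxyphenyl)-4H-pyran-2-yl]cyclobut-2-en-1-one
Product: 13 serpyllin (5-hydroxy-7,8-dimethoxy-2-(2,3,4-trimethoxyphenyl)-4H-chromen-4-one), via dienylketene 11 (not isolated), via 4aH-chromene-4,5-dione 12 (not isolated)
Conditions: degassed toluene (0.01 M), 110 °C, argon
Reagents that add atoms: none
Why: Moore–Liebeskind cyclobutenone ring expansion; the closest known reaction type is the thermolysis of 4-alkenyl- and 4-(hetero)aryl-4-alkoxy- or 4-hydroxycyclobutenones to hydroquinone monoethers. Heating opens the cyclobutenone C1–C4 bond of 10 in a conrotatory 4π-electrocyclic reaction, and torquoselectivity turns the C4 methoxy donor outward and the pyranonyl group inward, so ketene 11 is formed with the (Z)-geometry in which the ketene carbon faces pyranone C5. A six-membered, all-carbon, disrotatory 6π-electrocyclic closure then joins the electrophilic ketene carbon to pyranone C5, the nucleophilic beta-carbon of the O1–C6=C5 enol ether, and closes ring A as dienone 12. The C4a–H of 12 lies between two carbonyl groups, so enolisation is fast and is driven by aromatisation of ring A, return of the pyranone conjugation and the C5–OH···O=C4 hydrogen bond. No stereocentre remains, since cyclobutenone C4 of 10 and C4a of 12 both become sp2. The selectivity needed is regiochemical and is secured by connectivity: pyranone C6 has only one carbon neighbour (C5; the other is O1), so only one closure exists, and OH, H, OMe and OMe at C5, C6, C7 and C8 are the substituents of cyclobutenone C1 to C4. The free hydroxyl is formed as such, so no ether has to be cleaved.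

## Compound list

1 | (E)-4-methoxybut-3-en-2-one | CO/C=C/C(C)=O | starting material
2 | 2,3,4-trimethoxybenzoyl chloride | COc1ccc(C(=O)Cl)c(OC)c1OC | starting material
3 | (E)-5-methoxy-1-(2,3,4-trimethoxyphenyl)pent-4-ene-1,3-dione | CO/C=C/C(=O)CC(=O)c1ccc(OC)c(OC)c1OC | intermediate
4 | 2-(2,3,4-trimethoxyphenyl)-4H-pyran-4-one | COc1ccc(-c2cc(=O)cco2)c(OC)c1OC | intermediate
5 | dimethyl squarate (3,4-dimethoxycyclobut-3-ene-1,2-dione) | COC1=C(OC)C(=O)C1=O | starting material
6 | 4-hydroxy-2,3-dimethoxycyclobut-2-en-1-one (racemic) | COC1=C(OC)C(O)C1=O | intermediate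
7 | 3-methoxycyclobut-3-ene-1,2-dione (methyl semisquarate) | COC1=CC(=O)C1=O | intermediate
8 | chloro[4-oxo-6-(2,3,4-trimethoxyphenyl)-4H-pyran-2-yl]magnesium (LiCl complex) | COc1ccc(-c2cc(=O)cc([Mg]Cl)o2)c(OC)c1OC | intermediate
9 | 4-hydroxy-3-methoxy-4-[4-oxo-6-(2,3,4-trimethoxyphenyl)-4H-pyran-2-yl]cyclobut-2-en-1-one (racemic) | COC1=CC(=O)C1(O)c1cc(=O)cc(-c2ccc(OC)c(OC)c2OC)o1 | intermediate
10 | 3,4-dimethoxy-4-[4-oxo-6-(2,3,4-trimethoxyphenyl)-4H-pyran-2-yl]cyclobut-2-en-1-one (racemic) | COC1=CC(=O)C1(OC)c1cc(=O)cc(-c2ccc(OC)c(OC)c2OC)o1 | intermediate
11 | (Z)-3,4-dimethoxy-4-[4-oxo-6-(2,3,4-trimethoxyphenyl)-4H-pyran-2-yl]buta-1,3-dien-1-one (dienylketene) | O=C=C/C(OC)=C(/OC)c1cc(=O)cc(-c2ccc(OC)c(OC)c2OC)o1 | intermediate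
12 | 7,8-dimethoxy-2-(2,3,4-trimethoxyphenyl)-4aH-chromene-4,5-dione (racemic) | COC1=CC(=O)C2C(=O)C=C(c3ccc(OC)c(OC)c3OC)OC2=C1OC | intermediate
13 | serpyllin, 5-hydroxy-7,8-dimethoxy-2-(2,3,4-trimethoxyphenyl)-4H-chromen-4-one | COc1ccc(-c2cc(=O)c3c(O)cc(OC)c(OC)c3o2)c(OC)c1OC | target

## Step count and risks

Total steps: 5. Longest linear sequence: 4 steps (steps 1, 3, 4, 5 from 1 and 2, or steps 2, 3, 4, 5 from 5).

The least certain steps, in route order:

**Step 3 (metalation and addition).** What is most likely to go wrong:
- Loss of site control in the deprotonation: removal of H3 or H5 next to the carbonyl, or of H5' ortho to a methoxy group on ring B, in place of H6.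
- Self-condensation of the C-magnesiated pyranone with unreacted 4 during the time the deprotonation needs.
- Attack at the wrong site of 7: conjugate addition at the methoxy-bearing carbon with loss of methoxide, or addition to the vinylogous ester carbonyl, which would transpose H and OMe in ring A.

Fallback, from 4, rejoining at 8 and hence 9: the carbanion is no longer made by deprotonation with a magnesium base. Compound 4 is zincated with TMPZnCl·LiCl (THF, rt) to chloro[4-oxo-6-(2,3,4-trimethoxyphenyl)-4H-pyran-2-yl]zinc F1, an organozinc too weakly nucleophilic to attack a second pyranone. Iodine then gives 2-iodo-6-(2,3,4-trimethoxyphenyl)-4H-pyran-4-one F2, which is isolated so that the position of substitution is secured and any isomer removed. Iodine–magnesium exchange on F2 with iPrMgCl·LiCl (THF, −78 °C) generates 8 within minutes at a temperature at which it should persist, and 7 is added at once to give 9.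

**Step 4 (O-methylation).** What is most likely to go wrong: base-induced ring cleavage of the strained beta-hydroxy ketone in 9, or methylation at the pyranone carbonyl oxygen to a 4-methoxypyrylium salt.

Fallback, from 9 to 13: the methyl group is put on after ring A is made. Carbinol 9 is heated unprotected (degassed toluene, 110 °C). The hydroxyl is also an outward-rotating donor, so the same ring expansion should give 5,8-dihydroxy-7-methoxy-2-(2,3,4-trimethoxyphenyl)-4H-chromen-4-one F3, which is kept under argon because it is a hydroquinone. MeI (1.1 equiv), K2CO3, acetone, rt should then methylate only O8, because the C5 hydroxyl is held in the hydrogen bond to C4=O, the classical selectivity of 5-hydroxyflavones; this gives 13.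

**Step 5 (key step).** What is most likely to go wrong: the 6π closure has to interrupt the cross-conjugation of the pyranone and may be slower than onto a plain alkene. The ketene could then be lost by dimerisation, by acylation of the phenol already formed, or by capture by adventitious water. Partial inward rotation of the methoxy group would give a ketene that cannot close at all.

Fallback, from 2, rejoining at F3 and ending at 13: ring A is taken from the aromatic pool and C8 is oxygenated last.
- The lithium polyanion of commercial 2',4',6'-trihydroxyacetophenone (LiN(SiMe3)2, 4 equiv, THF, −78 °C) is C-aroylated with 2 to give 1-(2,4,6-trihydroxyphenyl)-3-(2,3,4-trimethoxyphenyl)propane-1,3-dione F4.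
- AcOH with catalytic H2SO4 at 95 °C closes ring C to 5,7-dihydroxy-2-(2,3,4-trimethoxyphenyl)-4H-chromen-4-one F5; the two ortho hydroxyls are equivalent here, so the closure is unambiguous.
- MeI (1 equiv), K2CO3, acetone methylates the non-chelated O7 to give 5-hydroxy-7-methoxy-2-(2,3,4-trimethoxyphenyl)-4H-chromen-4-one F6.
- Elbs persulfate oxidation (K2S2O8, aqueous KOH, pyridine) attacks the position para to the C5 phenoxide and gives potassium 5-hydroxy-7-methoxy-4-oxo-2-(2,3,4-trimethoxyphenyl)-4H-chromen-8-yl sulfate F7.
- Aqueous HCl hydrolyses F7 to the hydroquinone F3 of the step 4 fallback, and the selective O8 methylation described there gives 13.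

This fallback is longer and depends on an oxidation that is typically inefficient, which is why it is held in reserve.

## Further compounds

F1 | step 3 | chloro[4-oxo-6-(2,3,4-trimethoxyphenyl)-4H-pyran-2-yl]zinc | COc1ccc(-c2cc(=O)cc([Zn]Cl)o2)c(OC)c1OC
F2 | step 3 | 2-iodo-6-(2,3,4-trimethoxyphenyl)-4H-pyran-4-one | COc1ccc(-c2cc(=O)cc(I)o2)c(OC)c1OC
F3 | step 4 | 5,8-dihydroxy-7-methoxy-2-(2,3,4-trimethoxyphenyl)-4H-chromen-4-one | COc1ccc(-c2cc(=O)c3c(O)cc(OC)c(O)c3o2)c(OC)c1OC
F4 | step 5 | 1-(2,4,6-trihydroxyphenyl)-3-(2,3,4-trimethoxyphenyl)propane-1,3-dione | COc1ccc(C(=O)CC(=O)c2c(O)cc(O)cc2O)c(OC)c1OC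
F5 | step 5 | 5,7-dihydroxy-2-(2,3,4-trimethoxyphenyl)-4H-chromen-4-one | COc1ccc(-c2cc(=O)c3c(O)cc(O)cc3o2)c(OC)c1OC
F6 | step 5 | 5-hydroxy-7-methoxy-2-(2,3,4-trimethoxyphenyl)-4H-chromen-4-one | COc1ccc(-c2cc(=O)c3c(O)cc(OC)cc3o2)c(OC)c1OC
F7 | step 5 | potassium 5-hydroxy-7-methoxy-4-oxo-2-(2,3,4-trimethoxyphenyl)-4H-chromen-8-yl sulfate | COc1ccc(-c2cc(=O)c3c(O)cc(OC)c(OS(=O)(=O)[O-])c3o2)c(OC)c1OC.[K+]
A1 | alternative 1 | 1-(2-hydroxy-3,4,6-trimethoxyphenyl)ethan-1-one | CC(=O)c1c(O)c(OC)c(OC)cc1OC
A2 | alternative 1 | 1-(2-hydroxy-3,4,6-trimethoxyphenyl)-3-(2,3,4-trimethoxyphenyl)propane-1,3-dione | COc1ccc(C(=O)CC(=O)c2c(O)c(OC)c(OC)cc2OC)c(OC)c1OC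
A3 | alternative 1 | 5,7,8-trimethoxy-2-(2,3,4-trimethoxyphenyl)-4H-chromen-4-one | COc1ccc(-c2cc(=O)c3c(OC)cc(OC)c(OC)c3o2)c(OC)c1OC
A4 | alternative 2 | 5-(benzyloxy)-7,8-dimethoxy-4H-chromen-4-one | COc1cc(OCc2ccccc2)c2c(=O)ccoc2c1OC
A5 | alternative 3 | pentacarbonyl{methoxy[4-oxo-6-(2,3,4-trimethoxyphenyl)-4H-pyran-2-yl]methylidene}chromium | COC(=[Cr](=C=O)(=C=O)(=C=O)(=C=O)=C=O)c1cc(=O)cc(-c2ccc(OC)c(OC)c2OC)o1
A6 | alternative 3 | 5-hydroxy-6,8-dimethoxy-2-(2,3,4-trimethoxyphenyl)-4H-chromen-4-one | COc1ccc(-c2cc(=O)c3c(O)c(OC)cc(OC)c3o2)c(OC)c1OC
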